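**Plan**

1. Numbering follows the oxolane name of the target and is also used for the matching atoms of acyclic precursors: O1, C2 (O–CH carrying the 14-oxopentadecyl chain), C3 (carries CO2H), C4 (carries CH3), C5 (lactone C=O).
2. Retrosynthetic cuts, in order: the C3 carboxyl goes back to an N-acyl oxazolidinone; the C4 methyl goes back to an exocyclic C4=CH2; the ring bond C2–C3 of the γ-lactone is cut; the resulting 1-chloroalkyl ester (C2–Cl, O1–C5) goes back to aldehyde plus acyl chloride; the imide N–C(=O) goes back to itaconic anhydride; the whole chain comes from ω-pentadecalactone.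
3. Forward: the keto aldehyde (3 steps) and the itaconic half-imide (1 step) are joined as a 1-chloroalkyl ester; the only ring, the γ-lactone, then closes by forming C2–C3; hydrogenation of the methylidene and cleavage of the auxiliary finish the route.
4. Enabling feature: O1–C5(=O)–C4 holds C2 and C3 in a 1,5-relationship. C2 is an aldehyde-level carbon that, as an O-acyl chlorohydrin, can become an acyloxy-stabilised cation. C3 is the α-carbon of the carboxyl and, with C4 as a methylidene, the only acidic position.
5. Stereochemistry: C3 from the (4S)-benzyl oxazolidinone (enolate face); C2 from the trans preference of the closing five-membered ring; C4 from hydrogenation of C4=CH2 on the face opposite the C3 acyl group.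
6. Helpers removed later: chloride (lost in the ring closure), C4=CH2 (becomes the methyl), oxazolidinone (cleaved in the last step).

Key step: step 6

Assumptions: the distal methyl ketone is carried unprotected, being a weaker Lewis base and carbon acid than the chelating imide. In the fallback to step 6 the quinine-derived catalyst is taken as the one that gives the (2S,3R)-oxetanone; its quinidine-derived pseudo-enantiomer would be used if the sense proved opposite.

**Route**

Step 1
Reactants: 1 oxacyclohexadecan-2-one (ω-pentadecalactone)
Product: 2 15-hydroxy-N-methoxy-N-methylpentadecanamide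
Conditions: MeNH(OMe)·HCl, i-PrMgCl, THF, −20 to 0 °C; aq. NH4Cl
Reagents that add atoms: N,O-dimethylhydroxylamine hydrochloride, CNOC.Cl
Why: The chloromagnesium amide of N,O-dimethylhydroxylamine should open the macrolactone at the acyl carbon (ester aminolysis to a Weinreb amide), freeing the primary alcohol whose carbon becomes C2.

Step 2
Reactants: 2 15-hydroxy-N-methoxy-N-methylpentadecanamide
Product: 3 16-hydroxyhexadecan-2-one
Conditions: MeMgBr (3 equiv), THF, 0 °C; aq. NH4Cl
Reagents that add atoms: methylmagnesium bromide, C[Mg]Br
Why: Weinreb ketone synthesis: after deprotonation of the hydroxyl, the chelated tetrahedral adduct resists a second addition and should give the methyl ketone on work-up.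

Step 3
Reactants: 3 16-hydroxyhexadecan-2-one
Product: 4 15-oxohexadecanal
Conditions: TEMPO (10 mol%), PhI(OAc)2, CH2Cl2, rt
Reagents that add atoms: none
Why: Oxoammonium-mediated oxidation (TEMPO/PhI(OAc)2) is selective for the primary alcohol and should stop at the aldehyde without touching the ketone.

Step 4
Reactants: 5 (4S)-4-benzyl-1,3-oxazolidin-2-one; 6 itaconic anhydride (3-methylideneoxolane-2,5-dione)
Product: 8 4-[(4S)-4-benzyl-2-oxo-1,3-oxazolidin-3-yl]-2-methylidene-4-oxobutanoic acid, via lithium salt 7 (not isolated)
Conditions: n-BuLi, THF, −78 °C; then 6, −78 °C; aq. HCl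
Reagents that add atoms: none
Why: N-Acylation of the lithiated oxazolidinone by the cyclic anhydride should occur at the more electrophilic, unconjugated carbonyl (the regiochemistry of alcoholysis of this anhydride), giving the half-imide whose free acrylic carboxyl is the future C5.

Step 5
Reactants: 8 4-[(4S)-4-benzyl-2-oxo-1,3-oxazolidin-3-yl]-2-methylidene-4-oxobutanoic acid; 4 15-oxohexadecanal
Product: 10 1-chloro-15-oxohexadecyl 4-[(4S)-4-benzyl-2-oxo-1,3-oxazolidin-3-yl]-2-methylidene-4-oxobutanoate (epimer mixture at the CHCl carbon), via acid chloride 9 (not isolated)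
Conditions: (COCl)2, cat. DMF, CH2Cl2, 0 °C to rt, evaporate; then 4, ZnCl2 (5 mol%), CH2Cl2, 0 °C to rt
Reagents that add atoms: oxalyl chloride, O=C(Cl)C(=O)Cl
Why: ZnCl2-catalysed addition of an acyl chloride across an aliphatic aldehyde C=O (the ketone is far less reactive) is the classical route to 1-chloroalkyl esters and should install the O1–C5 tether and the leaving group on C2 in one operation.

Step 6
Reactants: 10 1-chloro-15-oxohexadecyl 4-[(4S)-4-benzyl-2-oxo-1,3-oxazolidin-3-yl]-2-methylidene-4-oxobutanoate
Product: 12 (4S)-4-benzyl-3-[(2S,3R)-4-methylidene-5-oxo-2-(14-oxopentadecyl)oxolane-3-carbonyl]-1,3-oxazolidin-2-one, via titanium enolate 11 (not isolated)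
Conditions: TiCl4 (1.1 equiv), i-Pr2NEt (1.2 equiv), CH2Cl2, −78 to 0 °C; aq. NH4Cl
Reagents that add atoms: none
Why: Proposed new method: TiCl4 chelates the imide of 10 and i-Pr2NEt removes the imide-α, allylic C3–H to give the chelated (Z)-trichlorotitanium enolate 11, while titanium-assisted loss of chloride turns the O-acylated chlorohydrin carbon C2 into an acyloxy-stabilised cation (contact ion pair) that the enolate carbon captures through the O1–C5 ester tether. The closest known reaction type is the alkylation of N-acyl oxazolidinone titanium enolates with ionisable α-chloro ethers, acetals and ortho esters, combined with the known Lewis-acid substitution of acylals and 1-haloalkyl esters by π-nucleophiles; the intramolecular, lactone-forming version is the new element. The oxolanone closes in a 5-(enolexo)-exo-tet mode (C3 attacks C2, chloride leaves exocyclically), and ionisation at C2 should loosen the ester resonance of O1 so that the s-cis geometry needed for a five-membered lactone is accessible. C3 (R) should be controlled by the (4S)-benzyl group, which shields one face of the chelated (Z)-enolate so that C2 bonds to the opposite face, in the sense of the intermolecular alkylations of this auxiliary. C2 (S) should be controlled in the cyclic transition state, where the long chain on the trigonal C2 turns away from the acyl oxazolidinone on C3 and gives the 2,3-trans lactone; the CHCl epimers of 10 converge because that centre is planarised. The step needs α- rather than γ-attack of the cross-conjugated dienolate and ring closure faster than reversion to aldehyde plus acyl chloride: γ-attack through the CH2 terminus would demand a 5-endo geometry with three trigonal ring atoms, the tether keeps the nucleophile next to the cation, and the C4 methylidene (no C4–H, no stereocentre) removes both a second enolisable site and any allylic-strain bias against the required face.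

Step 7
Reactants: 12 (4S)-4-benzyl-3-[(2S,3R)-4-methylidene-5-oxo-2-(14-oxopentadecyl)oxolane-3-carbonyl]-1,3-oxazolidin-2-one
Product: 13 (4S)-4-benzyl-3-[(2S,3R,4S)-4-methyl-5-oxo-2-(14-oxopentadecyl)oxolane-3-carbonyl]-1,3-oxazolidin-2-one
Conditions: H2 (1 atm), 10% Pd/C, EtOAc, rt
Reagents that add atoms: none
Why: Heterogeneous syn-hydrogenation of the α-methylene lactone should deliver hydrogen to the face opposite the bulky C3 acyl group, placing the new methyl cis to it and setting C4 (S), while the ketone, lactone and imide are inert under these conditions.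

Step 8
Reactants: 13 (4S)-4-benzyl-3-[(2S,3R,4S)-4-methyl-5-oxo-2-(14-oxopentadecyl)oxolane-3-carbonyl]-1,3-oxazolidin-2-one
Product: 15 (2S,3R,4S)-4-methyl-5-oxo-2-(14-oxopentadecyl)oxolane-3-carboxylic acid, via peroxy acid 14 (not isolated)
Conditions: LiOH, H2O2, THF/H2O, 0 °C; then Na2SO3; then HCl to pH 2
Reagents that add atoms: hydrogen peroxide, OO
Why: Hydroperoxide attacks the exocyclic imide carbonyl selectively (standard oxazolidinone cleavage), sulfite reduces the peroxy acid 14, and acidification re-closes any lactone opened by hydroxide, so no bond to a stereocentre is broken under these cold, brief conditions.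

**Compound list**

1 | oxacyclohexadecan-2-one (ω-pentadecalactone) | O=C1CCCCCCCCCCCCCCO1 | starting material
2 | 15-hydroxy-N-methoxy-N-methylpentadecanamide | CON(C)C(=O)CCCCCCCCCCCCCCO | intermediate
3 | 16-hydroxyhexadecan-2-one | CC(=O)CCCCCCCCCCCCCCO | intermediate
4 | 15-oxohexadecanal | CC(=O)CCCCCCCCCCCCCC=O | intermediate
5 | (4S)-4-benzyl-1,3-oxazolidin-2-one | O=C1OC[C@H](Cc2ccccc2)N1 | starting material
6 | itaconic anhydride (3-methylideneoxolane-2,5-dione) | C=C1CC(=O)OC1=O | starting material
7 | lithium (4S)-4-benzyl-2-oxo-1,3-oxazolidin-3-ide | [Li]N1[C@@H](Cc2ccccc2)COC1=O | intermediate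
8 | 4-[(4S)-4-benzyl-2-oxo-1,3-oxazolidin-3-yl]-2-methylidene-4-oxobutanoic acid | OC(=O)C(=C)CC(=O)N1[C@@H](Cc2ccccc2)COC1=O | intermediate
9 | 4-[(4S)-4-benzyl-2-oxo-1,3-oxazolidin-3-yl]-2-methylidene-4-oxobutanoyl chloride | ClC(=O)C(=C)CC(=O)N1[C@@H](Cc2ccccc2)COC1=O | intermediate
10 | 1-chloro-15-oxohexadecyl 4-[(4S)-4-benzyl-2-oxo-1,3-oxazolidin-3-yl]-2-methylidene-4-oxobutanoate (epimer mixture at the CHCl carbon) | CC(=O)CCCCCCCCCCCCCC(Cl)OC(=O)C(=C)CC(=O)N1[C@@H](Cc2ccccc2)COC1=O | intermediate
11 | trichlorotitanium (Z)-enolate of 10 | Cl[Ti](Cl)(Cl)O/C(=C\C(=C)C(=O)OC(Cl)CCCCCCCCCCCCCC(C)=O)N1[C@@H](Cc2ccccc2)COC1=O | intermediate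
12 | (4S)-4-benzyl-3-[(2S,3R)-4-methylidene-5-oxo-2-(14-oxopentadecyl)oxolane-3-carbonyl]-1,3-oxazolidin-2-one | CC(=O)CCCCCCCCCCCCC[C@@H]1OC(=O)C(=C)[C@H]1C(=O)N2[C@@H](Cc3ccccc3)COC2=O | intermediate
13 | (4S)-4-benzyl-3-[(2S,3R,4S)-4-methyl-5-oxo-2-(14-oxopentadecyl)oxolane-3-carbonyl]-1,3-oxazolidin-2-one | CC(=O)CCCCCCCCCCCCC[C@@H]1OC(=O)[C@@H](C)[C@H]1C(=O)N2[C@@H](Cc3ccccc3)COC2=O | intermediate
14 | (2S,3R,4S)-4-methyl-5-oxo-2-(14-oxopentadecyl)oxolane-3-carboperoxoic acid | CC(=O)CCCCCCCCCCCCC[C@@H]1OC(=O)[C@@H](C)[C@H]1C(=O)OO | intermediate
15 | (2S,3R,4S)-4-methyl-5-oxo-2-(14-oxopentadecyl)oxolane-3-carboxylic acid | CC(=O)CCCCCCCCCCCCC[C@@H]1OC(=O)[C@@H](C)[C@H]1C(=O)O | target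

**Step count and risks**

Total: 8 steps. Longest linear sequence: 7 steps (1, 2, 3, 5, 6, 7, 8); step 4 is a one-step branch.

Steps most likely to fail:

Step 6 (proposed new method). The ionised chloroester may revert to aldehyde plus acyl chloride, after which the enolate could react by intermolecular aldol with the opposite facial sense. The dienolate may also be reprotonated to the conjugated alkene, or the exocyclic double bond of the product may migrate into the ring. The fallback uses only known chemistry, sets out from aldehyde 4 and comes back to the route at 15. Commercial dimethyl (2S)-2-methylbutanedioate is saponified at its less hindered, unbranched ester (LiOH, 1 equiv) to (3S)-4-methoxy-3-methyl-4-oxobutanoic acid F1. Oxalyl chloride converts this into methyl (2S)-4-chloro-2-methyl-4-oxobutanoate F2. Slow addition of F2 to 4 with O-trimethylsilylquinine (10 mol%), LiClO4 and i-Pr2NEt at −78 °C generates the ketene methyl (2S)-2-methyl-4-oxobut-3-enoate F3 (not isolated). Its catalyst-bound enolate should undergo the cinchona alkaloid/Lewis acid catalysed acyl halide–aldehyde cyclocondensation to the cis-β-lactone methyl (2S)-2-[(2S,3R)-4-oxo-2-(14-oxopentadecyl)oxetan-3-yl]propanoate F4. LiOH then opens the β-lactone at its acyl carbon and hydrolyses the methyl ester, and acidification closes the hydroxy diacid onto the carboxyl attached to C4, giving 15. In this fallback C2 and C3 come from the catalyst (cis-β-lactone becomes 2,3-trans γ-lactone) and C4 from the chiral pool.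

Step 5. The acryloyl-type chloride 9 may be lost by attack of the imide carbonyl or by polymerisation, or the chloroester equilibrium may not favour 10. The fallback sets out from 4 and 8 and comes back at 12. Acetyl chloride and ZnCl2 convert 4 into 1-chloro-15-oxohexadecyl acetate F5. Alkylation of the caesium salt of 8 (Cs2CO3, DMF) with F5 gives the mixed acylal 1-(acetyloxy)-15-oxohexadecyl 4-[(4S)-4-benzyl-2-oxo-1,3-oxazolidin-3-yl]-2-methylidene-4-oxobutanoate F6, by the carboxylate alkylation used for acyloxyalkyl esters. Under the conditions of step 6, F6 should lose acetate in place of chloride and close to 12, so 9 is never formed.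

Step 7. The exocyclic double bond may migrate into the ring on the palladium surface, or hydrogen may be delivered with poor facial selectivity. The fallback sets out from 12 and comes back at 13 without new isolated compounds. Conjugate reduction with [(Ph3P)CuH]6 in toluene gives a copper enolate; protonation with t-BuOH on the face opposite the C3 acyl group should set C4 by kinetic protonation instead of by surface hydrogenation. The ketone and the imide are not reduced by this reagent.

**Further compounds**

F1 | step 6 | (3S)-4-methoxy-3-methyl-4-oxobutanoic acid | COC(=O)[C@@H](C)CC(=O)O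
F2 | step 6 | methyl (2S)-4-chloro-2-methyl-4-oxobutanoate | COC(=O)[C@@H](C)CC(=O)Cl
F3 | step 6 | methyl (2S)-2-methyl-4-oxobut-3-enoate | COC(=O)[C@@H](C)C=C=O
F4 | step 6 | methyl (2S)-2-[(2S,3R)-4-oxo-2-(14-oxopentadecyl)oxetan-3-yl]propanoate | CC(=O)CCCCCCCCCCCCC[C@@H]1OC(=O)[C@@H]1[C@H](C)C(=O)OC
F5 | step 5 | 1-chloro-15-oxohexadecyl acetate | CC(=O)CCCCCCCCCCCCCC(Cl)OC(C)=O
F6 | step 5 | 1-(acetyloxy)-15-oxohexadecyl 4-[(4S)-4-benzyl-2-oxo-1,3-oxazolidin-3-yl]-2-methylidene-4-oxobutanoate | CC(=O)CCCCCCCCCCCCCC(OC(C)=O)OC(=O)C(=C)CC(=O)N1[C@@H](Cc2ccccc2)COC1=O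
F0 | step 7 | none | none
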